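## Structural features

The target is a depside. Ring A is a 2,4-dihydroxy-6-pentylbenzoyl unit and ring B is a 2-hydroxy-6-propylbenzoic acid; the only link is an aryl ester from the ring A carboxyl carbon to O4 of ring B. There are two benzene rings, two unbranched alkyl chains and no stereocentre, so the problem is one of regiochemistry and chemoselectivity. Ring B has two phenolic oxygens (O2 and O4) that must be told apart, and its C1 carboxyl must end free while the ring A carboxyl ends as the ester. The fragile points are the depside ester (cleaved or exchanged by hydroxide and alkoxide), the two salicylic-acid-type units (decarboxylation on heating or in strong acid) and the electron-rich resorcinol rings (halogenation, oxidation). The ring A acyl carbon lies between an oxygen substituent and the pentyl chain, which slows ester formation but shields the ester once it exists. The real difficulty is to place this hindered ester on O4 alone and then to unmask three hydroxyl functions without hydrolysis. The key step uses the fact that C1 with its carboxyl, C2 and O2 of ring B map onto a malonate, and C3 to C6 with the propyl group map onto hept-3-en-2-one. Ring B can therefore be made as a 2,4-dioxocyclohexane-1-carboxylate, in which O4 is the open end of a vinylogous acid and O2 is shielded by the C1 ester.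

## Logic of the disconnections

16 to 15. The three benzyl–oxygen bonds (O2 and O4 of ring A, the carboxyl oxygen of ring B) are cut last. Benzyl is the one group that leaves under neutral, non-hydrolytic conditions in a single operation, so the depside ester and the decarboxylation-prone acid are not endangered. The gain is that every acidic OH is masked by one kind of group. The demand is that hydrogenolysis be the final step, in an aprotic solvent, on material free of catalyst poisons.

15 to 11 (through 14, 13 and 12). The aromaticity of ring B is removed by adding two hydrogens across C1–C6. At the dihydro level O2 and O4 are no longer two similar phenols. The forward dehydrogenation must be mild enough for a vinylogous anhydride and must leave ring A alone, whose two free positions are each activated by two benzyloxy groups. Electrophilic bromine would meet neither condition: it can brominate ring A, and a C1 bromide formed anti to the propyl group has no anti-periplanar C6–H for elimination. A selenium electrophile at C1 followed by syn elimination of 13 fits the stereochemistry, because selenium entering anti to propyl lies on the same face as the C6 hydrogen.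

11 to 10 and 6. The ester bond between the ring A carbonyl carbon and O4 is cut. This is the convergent cut and gives two fragments of similar size. The forward step must acylate an ambident enolate (O2, C3, O4) on O4 only, with a hindered acid chloride and without a nucleophilic catalyst that would move the acyl group to C3.

10 to 7 and 8 (through 9). The C1–C6 and C2–C3 bonds are cut. Ring B with all four substituents in place then comes from two purchased compounds. The benzyl ester that the final step removes is already present in 7, so no design change to this pair is needed. The forward step needs one equivalent of the matching alkoxide, conjugate addition before ring closure, and a cold acidic work-up that spares the β-keto ester.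

6 to 5 to 4. The C–Cl bond and then one C–O bond of the carboxyl are removed as functional-group changes. The oxidation must not chlorinate the electron-rich ring. The activation must avoid Lewis acids and heat, which would strip the ortho benzyl ether.

4 to 2 (through 3). The bond from ring A C1 to the formyl carbon is cut, because that carbon can be delivered by electrophilic substitution. The forward step must attack the position flanked by pentyl and benzyloxy (para to the other benzyloxy) and not the position between the two benzyloxy groups.

2 to 1. The two benzyl–oxygen bonds are cut. Benzylation before formylation avoids the slow alkylation of a hydrogen-bonded ortho-hydroxy aldehyde and removes the competing site between two free hydroxyls.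

## Other disconnections considered

Alternative 1: The cut is the ring A C1–C6 bond of benzyl 4-[(2,4-dihydroxy-6-pentylbenzoyl)oxy]-2-hydroxy-6-propylbenzoate A2. Ring A unravels to the 3,5,7-trioxododecanoyl chain of benzyl 2-hydroxy-6-propyl-4-[(3,5,7-trioxododecanoyl)oxy]benzoate A1, already esterified to O4 of ring B.
- Forward key step: mild base and then acid should make chain C2 add to the C7 ketone; dehydration and enolisation would then give ring A. A1 would come from benzyl 2,4-dihydroxy-6-propylbenzoate A3 and the acylketene released on heating 6-(2,4-dioxononyl)-2,2-dimethyl-4H-1,3-dioxin-4-one A4.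
- In its favour: ring A would appear with free phenols, so only one benzyl group has to be removed. The ester bond is made by ketene capture before the acyl carbon becomes hindered, which is a real advantage over step 6.
- Against it: A1 is an aryl ester next to a polyketone. The aryloxide is a good leaving group, so pyranone formation from the C5 enol oxygen and a C6-to-C1 Claisen closure, both with loss of A3, would compete with the aldol. Phenols also capture acylketenes less readily than alcohols do. A3 still has to be made, most simply by step 5 plus an aromatisation, so the ring B work is not saved.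
- Comparison: both plans build one ring from open-chain carbonyl compounds. The chosen annulation has one reasonable course, while the fold of A1 has three. The operation count is about equal (roughly seven against eight). On protecting-group economy Alternative 1 is the better; on predictability the chosen plan is.

Alternative 2: The cut removes the propyl group and the carboxyl carbon from ring B, leaving an aryne.
- Forward key step: bromine–lithium exchange on 2-bromo-1-fluoro-3,5-dimethoxybenzene A5 and loss of LiF would give 3,5-dimethoxybenzyne A6. Propylmagnesium bromide should add at the carbon remote from the neighbouring methoxy group, and CO2 would trap the arylmetal to give 2,4-dimethoxy-6-propylbenzoic acid A7.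
- In its favour: two adjacent C–C bonds are set in one operation on a ready-made arene. The regiochemistry follows from the inductive pull of the flanking methoxy group. No dehydrogenation and no selenium are needed; on this point it is the better plan.
- Against it: the methyl ethers must be cleaved with a strong Lewis acid to 2,4-dihydroxy-6-propylbenzoic acid A8, which decarboxylates easily. A8 must then be benzylated on the carboxyl to A3 and acylated with 6. The O2/O4 distinction then rests only on the hydrogen bond of the 2-OH. Butyllithium or the aryllithium can add to A6 in competition with the Grignard reagent, and the step needs cryogenic organometallics.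
- Comparison: the aryne step is mechanistically sound and equal to the chosen key step in regiocontrol at C1 and C6. The ring B branch would take about six operations against four, so the whole route is about two steps longer. It also leaves the oxygen differentiation unsolved.

Alternative 3: The cut removes both bonds at the ester carbonyl carbon (ring A C1–carbonyl and carbonyl–O4).
- Forward key step: 1,5-bis(benzyloxy)-2-iodo-3-pentylbenzene A9, CO and the 4-OH of A3 would combine under Pd(OAc)2, Xantphos and Et3N. Oxidative addition to zerovalent palladium, CO insertion and capture of the aroyl palladium by the phenoxide would give the tribenzyl depside A10, which is identical with 15.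
- In its favour: A9 is one iodination away from 2, so ring A needs two steps, not four. A3 would come from 10 by one aromatisation with no ring A present. The labile enol ester 11 is avoided. The total is about six steps against eight, so on step count and on handling of sensitive intermediates this alternative is the better.
- Against it: the iodide is electron-rich and has two ortho substituents. Capture of so hindered an aroyl palladium by a weakly nucleophilic phenol is the slow event, and loss of iodine by reduction or direct C–O coupling may compete. The plan uses toxic CO under pressure. The choice between the 4-OH and 2-OH of A3 again rests on the hydrogen bond, and the iodination of 2 must avoid the position between the benzyloxy groups.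
- Comparison: both plans make the same bond at the same hindered carbon and end with the same hydrogenolysis (equal). The acid chloride route is longer but more certain at the point of convergence, and it builds the O2/O4 distinction into the substrate.

Key step: step 5

Remark on the chemistry: 10 to 13 are racemates drawn as one enantiomer; their C1 and C6 centres are destroyed in step 7 and the target has no stereocentre. The configuration drawn for 10 was checked and is the trans isomer, and the skeletons of 7, 8 and 10 needed no correction.

## Steps

Step 1
Reactants: 1 5-pentylbenzene-1,3-diol (olivetol)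
Product: 2 1,3-bis(benzyloxy)-5-pentylbenzene
Conditions: BnBr, K2CO3, DMF, rt → 50 °C
Reagents that add atoms: benzyl bromide, BrCc1ccccc1
Why: Williamson ether synthesis; carbonate in a dipolar aprotic solvent favours O- over C-alkylation of the resorcinol, and both phenols are unhindered.

Step 2
Reactants: 2 1,3-bis(benzyloxy)-5-pentylbenzene
Product: 4 2,4-bis(benzyloxy)-6-pentylbenzaldehyde, via aryl iminium chloride 3 (not isolated)
Conditions: POCl3, DMF, 0 → 70 °C; then aq. NaOAc, rt
Reagents that add atoms: N,N-dimethylformamide, CN(C)C=O; water, O
Why: Vilsmeier–Haack formylation; the chloroiminium ion should attack para to one benzyloxy group at one of the two equivalent positions next to the pentyl chain, not the more crowded position between the two benzyloxy groups, and hydrolysis of 3 releases the aldehyde.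

Step 3
Reactants: 4 2,4-bis(benzyloxy)-6-pentylbenzaldehyde
Product: 5 2,4-bis(benzyloxy)-6-pentylbenzoic acid
Conditions: NaClO2, NaH2PO4, 2-methylbut-2-ene, t-BuOH/THF/H2O, 0 °C → rt
Reagents that add atoms: sodium chlorite, [Na+].[O-]Cl=O
Why: Pinnick oxidation; chlorous acid oxidises the aldehyde without touching benzyl ethers, and the alkene scavenger removes hypochlorous acid before it can chlorinate the electron-rich ring.

Step 4
Reactants: 5 2,4-bis(benzyloxy)-6-pentylbenzoic acid
Product: 6 2,4-bis(benzyloxy)-6-pentylbenzoyl chloride
Conditions: (COCl)2, DMF (cat.), CH2Cl2, 0 °C → rt; evaporate, use crude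
Reagents that add atoms: oxalyl chloride, O=C(Cl)C(=O)Cl
Why: Acid chloride formation under DMF catalysis; only gases are released, and the low temperature and absence of Lewis acid should keep the ortho benzyl ether intact.

Step 5
Reactants: 7 dibenzyl malonate; 8 (E)-hept-3-en-2-one
Product: 10 benzyl trans-4-hydroxy-2-oxo-6-propylcyclohex-3-ene-1-carboxylate (racemic), via open-chain Michael adduct 9 (not isolated)
Conditions: NaH, BnOH, THF, 0 °C (forms NaOBn); 7, then slow addition of 8, rt → 65 °C; then 1 M HCl, 0 °C
Reagents that add atoms: none
Why: Tandem Michael addition–Claisen (Dieckmann-type) condensation, the established route from malonates and alk-3-en-2-ones to 6-alkyl-2,4-dioxocyclohexanecarboxylates. The sodium enolate of 7 adds to the propyl-bearing β-carbon of 8 (C1–C6 bond) to give 9; proton transfer then forms the methyl-side enolate of the ketone, whose carbon attacks one benzyl ester carbonyl (C2–C3 bond) and expels benzyloxide. The ring closes in a 6-(enolendo)-exo-trig mode, and the sequence is driven forward because the product, a vinylogous acid, is deprotonated and leaves the equilibrium as its sodium enolate. The regiochemistry follows from the order of events: the soft malonate anion adds 1,4 first, and afterwards only the terminal methyl of the ketone can reach an ester carbonyl through a six-membered transition state. C1 and C6 become stereocentres; C1 is epimerisable, so ester and propyl should settle trans (both equatorial) under thermodynamic control, as a racemate, and both centres disappear in step 7. Benzyloxide matches the ester groups, so alkoxide exchange changes nothing; one equivalent is needed. Cold acidification protonates the enolate without hydrolysis and decarboxylation of the β-keto ester, and the acidity of 10 allows purification by base extraction.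

Step 6
Reactants: 10 benzyl trans-4-hydroxy-2-oxo-6-propylcyclohex-3-ene-1-carboxylate (racemic); 6 2,4-bis(benzyloxy)-6-pentylbenzoyl chloride
Product: 11 benzyl trans-4-{[2,4-bis(benzyloxy)-6-pentylbenzoyl]oxy}-2-oxo-6-propylcyclohex-3-ene-1-carboxylate (racemic)
Conditions: Et3N (1.1 equiv), CH2Cl2, −20 °C → rt, no DMAP
Reagents that add atoms: none
Why: O-Acylation of a cyclic 1,3-dione enolate by an acid chloride; O4 is flanked only by the C5 methylene whereas O2 is shielded by the C1 ester and the C6 propyl group, so the bulky aroyl chloride should go to O4. Leaving out nucleophilic catalysts suppresses the O-to-C acyl shift to C3, and the O4 ester keeps the C2 ketone as a chelated β-keto ester, so it is also the more stable isomer.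

Step 7
Reactants: 11 benzyl trans-4-{[2,4-bis(benzyloxy)-6-pentylbenzoyl]oxy}-2-oxo-6-propylcyclohex-3-ene-1-carboxylate (racemic)
Product: 15 benzyl 4-{[2,4-bis(benzyloxy)-6-pentylbenzoyl]oxy}-2-hydroxy-6-propylbenzoate, via C1 phenylselenide 12 (not isolated), via selenoxide 13 (not isolated), via cyclohexadienone tautomer 14 (not isolated)
Conditions: PhSeCl, pyridine, CH2Cl2, 0 °C; wash with cold 1 M HCl; then 30% H2O2, CH2Cl2, 0 °C → rt
Reagents that add atoms: none
Why: α-Selenenylation of the β-keto ester at C1 followed by selenoxide syn elimination; selenium should enter anti to the propyl group and so lie syn to the only available β-hydrogen (C6–H). Elimination gives the cross-conjugated dienone 14, which is the keto tautomer of the phenol and tautomerises to 15. A selenium electrophile buffered by pyridine is much less prone than bromine to attack ring A, and the conditions are neutral and cold enough for the enol ester.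

Step 8
Reactants: 15 benzyl 4-{[2,4-bis(benzyloxy)-6-pentylbenzoyl]oxy}-2-hydroxy-6-propylbenzoate
Product: 16 4-[(2,4-dihydroxy-6-pentylbenzoyl)oxy]-2-hydroxy-6-propylbenzoic acid
Conditions: H2 (1 atm), 10% Pd/C, EtOAc, rt
Reagents that add atoms: none
Why: Catalytic hydrogenolysis of two aryl benzyl ethers and one benzyl ester; the aryl ester and both arenes are inert under these conditions, and an aprotic solvent excludes ester exchange.

## Compound list

1 | 5-pentylbenzene-1,3-diol (olivetol) | CCCCCc1cc(O)cc(O)c1 | starting material
2 | 1,3-bis(benzyloxy)-5-pentylbenzene | CCCCCc1cc(OCc2ccccc2)cc(OCc2ccccc2)c1 | intermediate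
3 | {[2,4-bis(benzyloxy)-6-pentylphenyl]methylidene}dimethyliminium chloride | CCCCCc1cc(OCc2ccccc2)cc(OCc2ccccc2)c1C=[N+](C)C.[Cl-] | intermediate (not isolated)
4 | 2,4-bis(benzyloxy)-6-pentylbenzaldehyde | CCCCCc1cc(OCc2ccccc2)cc(OCc2ccccc2)c1C=O | intermediate
5 | 2,4-bis(benzyloxy)-6-pentylbenzoic acid | CCCCCc1cc(OCc2ccccc2)cc(OCc2ccccc2)c1C(=O)O | intermediate
6 | 2,4-bis(benzyloxy)-6-pentylbenzoyl chloride | CCCCCc1cc(OCc2ccccc2)cc(OCc2ccccc2)c1C(=O)Cl | intermediate
7 | dibenzyl malonate | O=C(CC(=O)OCc1ccccc1)OCc1ccccc1 | starting material
8 | (E)-hept-3-en-2-one | CCC/C=C/C(C)=O | starting material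
9 | dibenzyl 2-(2-oxoheptan-4-yl)propanedioate (racemic) | CCCC(CC(C)=O)C(C(=O)OCc1ccccc1)C(=O)OCc1ccccc1 | intermediate (not isolated)
10 | benzyl trans-4-hydroxy-2-oxo-6-propylcyclohex-3-ene-1-carboxylate (racemic; one enantiomer drawn) | CCC[C@@H]1CC(O)=CC(=O)[C@H]1C(=O)OCc1ccccc1 | intermediate
11 | benzyl trans-4-{[2,4-bis(benzyloxy)-6-pentylbenzoyl]oxy}-2-oxo-6-propylcyclohex-3-ene-1-carboxylate (racemic; one enantiomer drawn) | CCC[C@@H]1CC(OC(=O)c2c(CCCCC)cc(OCc3ccccc3)cc2OCc2ccccc2)=CC(=O)[C@H]1C(=O)OCc1ccccc1 | intermediate
12 | benzyl 4-{[2,4-bis(benzyloxy)-6-pentylbenzoyl]oxy}-2-oxo-1-(phenylselanyl)-6-propylcyclohex-3-ene-1-carboxylate (racemic; selenium trans to propyl) | CCC[C@@H]1CC(OC(=O)c2c(CCCCC)cc(OCc3ccccc3)cc2OCc2ccccc2)=CC(=O)[C@]1([Se]c4ccccc4)C(=O)OCc1ccccc1 | intermediate (not isolated)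
13 | benzyl 4-{[2,4-bis(benzyloxy)-6-pentylbenzoyl]oxy}-2-oxo-1-(phenylseleninyl)-6-propylcyclohex-3-ene-1-carboxylate (racemic at carbon; selenium centre undefined) | CCC[C@@H]1CC(OC(=O)c2c(CCCCC)cc(OCc3ccccc3)cc2OCc2ccccc2)=CC(=O)[C@]1([Se](=O)c4ccccc4)C(=O)OCc1ccccc1 | intermediate (not isolated)
14 | benzyl 4-{[2,4-bis(benzyloxy)-6-pentylbenzoyl]oxy}-6-oxo-2-propylcyclohexa-1,4-diene-1-carboxylate | CCCC1=C(C(=O)OCc2ccccc2)C(=O)C=C(OC(=O)c2c(CCCCC)cc(OCc3ccccc3)cc2OCc2ccccc2)C1 | intermediate (not isolated)
15 | benzyl 4-{[2,4-bis(benzyloxy)-6-pentylbenzoyl]oxy}-2-hydroxy-6-propylbenzoate | CCCCCc1cc(OCc2ccccc2)cc(OCc2ccccc2)c1C(=O)Oc1cc(O)c(C(=O)OCc2ccccc2)c(CCC)c1 | intermediate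
16 | 4-[(2,4-dihydroxy-6-pentylbenzoyl)oxy]-2-hydroxy-6-propylbenzoic acid | CCCCCc1cc(O)cc(O)c1C(=O)Oc1cc(O)c(C(=O)O)c(CCC)c1 | target

## Step count and least certain steps

Total: 8 steps. Longest linear sequence: 7 steps (1 → 2 → 4 → 5 → 6 → 11 → 15 → 16, steps 1, 2, 3, 4, 6, 7 and 8). The ring B branch from 7 and 8 takes 4 steps (5, 6, 7, 8).

Step 5 (key step). The likeliest failures are self-condensation and deconjugation of the enolisable enone 8 under alkoxide, a second conjugate addition, and stalling at 9 if the Claisen closure is slow in THF. Hydrolysis and decarboxylation of the β-keto ester could also occur during acidification. The fallback sets out from 7 and changes the first bond-forming event. Knoevenagel condensation of 7 with butanal (piperidine, AcOH, toluene, removal of water) should give dibenzyl 2-butylidenemalonate F1. A Mukaiyama–Michael addition of 2-(trimethylsilyloxy)propene to F1 (TiCl4, CH2Cl2, −78 °C) would then form the C5–C6 bond and deliver 9 as an isolated, purified compound, so the route is rejoined at 9. Closure of pure 9 with NaOBn in THF then leads to 10 with no enone present.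

Step 6. Site selectivity on the ambident enolate may be lost (attack at O2 or C3, or base-promoted O-to-C acyl shift). Acyl transfer from the hindered chloride may be slow, and the vinylogous anhydride may hydrolyse during work-up or chromatography. The fallback sets out from 10 and aromatises before acylating. Bromination–dehydrobromination of the free dione (Br2, DMF, 0 → 80 °C), the long-established way to aromatise 2,4-dioxocyclohexanecarboxylates, should give benzyl 2,4-dihydroxy-6-propylbenzoate F2. Its 2-OH is tied to the ester carbonyl by a hydrogen bond, so acylation with 6 (K2CO3, acetone, rt) should take place on the 4-OH. The route is rejoined at 15, and 11 and step 7 are bypassed.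

Step 7. The enol ester may be cleaved or its acyl group transferred by chloride or pyridine during selenenylation. Selenium may also enter on the face syn to propyl, which leaves no syn hydrogen for elimination. Seleninic or perseleninic acid may oxidise ring A or the new phenol. The fallback sets out from 11 and uses palladium in place of selenium. Silylation (TMSOTf, Et3N, CH2Cl2, 0 °C) should give benzyl 4-{[2,4-bis(benzyloxy)-6-pentylbenzoyl]oxy}-6-propyl-2-(trimethylsilyloxy)cyclohexa-1,3-diene-1-carboxylate F3. A Saegusa–Ito oxidation of F3 (Pd(OAc)2, MeCN, rt) would pass through a divalent palladium enolate at C1 and lose the C6 hydrogen by β-hydride elimination, giving 14 and zerovalent palladium. Tautomerisation of 14 returns the route to 15.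

Step 8. Residual selenium may poison the palladium catalyst, the hindered ortho benzyl ether may be cleaved only slowly, and a long reaction time invites hydrolysis of the depside. The fallback sets out from 15 and uses a Lewis acid in place of hydrogen: BCl3 with pentamethylbenzene as benzyl cation scavenger (CH2Cl2, −78 °C) should cleave the two aryl benzyl ethers and the benzyl ester and give 16 directly, with no new intermediate.

## Further compounds

F1 | step 5 | dibenzyl 2-butylidenemalonate | CCCC=C(C(=O)OCc1ccccc1)C(=O)OCc1ccccc1
F2 | step 6 | benzyl 2,4-dihydroxy-6-propylbenzoate | CCCc1cc(O)cc(O)c1C(=O)OCc1ccccc1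
F3 | step 7 | benzyl 4-{[2,4-bis(benzyloxy)-6-pentylbenzoyl]oxy}-6-propyl-2-(trimethylsilyloxy)cyclohexa-1,3-diene-1-carboxylate (racemic) | CCCC1CC(OC(=O)c2c(CCCCC)cc(OCc3ccccc3)cc2OCc2ccccc2)=CC(O[Si](C)(C)C)=C1C(=O)OCc1ccccc1
F0 | step 8 | none | none
A1 | alternative 1 | benzyl 2-hydroxy-6-propyl-4-[(3,5,7-trioxododecanoyl)oxy]benzoate | CCCCCC(=O)CC(=O)CC(=O)CC(=O)Oc1cc(O)c(C(=O)OCc2ccccc2)c(CCC)c1
A2 | alternative 1 | benzyl 4-[(2,4-dihydroxy-6-pentylbenzoyl)oxy]-2-hydroxy-6-propylbenzoate | CCCCCc1cc(O)cc(O)c1C(=O)Oc1cc(O)c(C(=O)OCc2ccccc2)c(CCC)c1
A3 | alternative 1 | benzyl 2,4-dihydroxy-6-propylbenzoate | CCCc1cc(O)cc(O)c1C(=O)OCc1ccccc1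
A4 | alternative 1 | 6-(2,4-dioxononyl)-2,2-dimethyl-4H-1,3-dioxin-4-one | CCCCCC(=O)CC(=O)CC1=CC(=O)OC(C)(C)O1
A5 | alternative 2 | 2-bromo-1-fluoro-3,5-dimethoxybenzene | COc1cc(F)c(Br)c(OC)c1
A6 | alternative 2 | 3,5-dimethoxybenzyne | COC1=CC(OC)=CC#C1
A7 | alternative 2 | 2,4-dimethoxy-6-propylbenzoic acid | CCCc1cc(OC)cc(OC)c1C(=O)O
A8 | alternative 2 | 2,4-dihydroxy-6-propylbenzoic acid | CCCc1cc(O)cc(O)c1C(=O)O
A9 | alternative 3 | 1,5-bis(benzyloxy)-2-iodo-3-pentylbenzene | CCCCCc1cc(OCc2ccccc2)cc(OCc2ccccc2)c1I
A10 | alternative 3 | benzyl 4-{[2,4-bis(benzyloxy)-6-pentylbenzoyl]oxy}-2-hydroxy-6-propylbenzoate (identical with 15) | CCCCCc1cc(OCc2ccccc2)cc(OCc2ccccc2)c1C(=O)Oc1cc(O)c(C(=O)OCc2ccccc2)c(CCC)c1
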